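**Retrosynthetic overview**

1. The target comes from one global hydrogenation of a penta-O-benzyl stilbene: the C=C becomes the CH2CH2 bridge and five OBn groups become OH.
2. Key disconnection: all three ArCH2–Ar bonds at once, by a threefold nickel-catalysed coupling of a tribromostilbene with three equivalents of the hydrazone of a 4-alkoxybenzaldehyde (aldehyde carbon used as a benzyl carbanion equivalent against C–Br carbons).
3. The central C=C comes from a ruthenium-catalysed hydrazone/aldehyde olefination of two bromobenzaldehydes (one aldehyde carbon reacts as a carbanion equivalent towards the other).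
4. The 2,6-dibromo ring A aldehyde comes from O-benzylation and double para-directed bromination of a 3-hydroxy-5-alkoxybenzaldehyde.
5. Ring order: no ring is formed; ring A, ring B and the three 4-oxybenzyl rings are all bought as intact benzenes and only joined.

Assumption: the target has no stereocentre and no stereogenic double bond, so it is achiral and there is no enantiomer to select; aldehydes 1, 4 and 7 are taken as catalogue compounds.

**Route**

Step 1
Reactants: 1 3-hydroxy-5-methoxybenzaldehyde
Product: 2 3-(benzyloxy)-5-methoxybenzaldehyde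
Conditions: BnBr (1.1 equiv), K2CO3 (1.5 equiv), DMF, 50 °C
Reagents that add atoms: benzyl bromide, BrCc1ccccc1
Why: Williamson ether synthesis; the phenoxide is alkylated cleanly by the benzylic bromide while the aldehyde is inert to carbonate.

Step 2
Reactants: 2 3-(benzyloxy)-5-methoxybenzaldehyde
Product: 3 3-(benzyloxy)-2,6-dibromo-5-methoxybenzaldehyde
Conditions: NBS (2.1 equiv), MeCN, 0 °C to 40 °C, dark
Reagents that add atoms: N-bromosuccinimide, O=C1CCC(=O)N1Br
Why: Electrophilic aromatic bromination; C2 and C6 are each para to one alkoxy group and ortho to the other, whereas C4 is only ortho/ortho and wedged between both alkoxy groups, so 3,5-dialkoxybenzaldehydes take two halogens next to the formyl group.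

Step 3
Reactants: 4 2-(benzyloxy)-5-bromobenzaldehyde; 3 3-(benzyloxy)-2,6-dibromo-5-methoxybenzaldehyde
Product: 6 (E)-1-(benzyloxy)-3-{2-[2-(benzyloxy)-5-bromophenyl]ethenyl}-2,4-dibromo-5-methoxybenzene, via 2-(benzyloxy)-5-bromobenzaldehyde hydrazone 5 (not isolated)
Conditions: 4 (1.3 equiv), N2H4·H2O (1.35 equiv), THF, rt, 1 h; then 3 (1.0 equiv), [Ru(p-cymene)Cl2]2 (2.5 mol%), Me2PCH2CH2PMe2 (5 mol%), KOtBu (50 mol%), THF, 45 °C
Reagents that add atoms: none
Why: Ruthenium-catalysed carbonyl reductive cross-coupling (hydrazone as carbanion equivalent, Wolff–Kishner-type N2 loss): the N-bound hydrazonide of 5 adds through its carbon to the electron-poor, non-enolisable aldehyde 3 in a six-membered transition state on divalent ruthenium, and the resulting hydroxy-diazene loses N2 and hydroxide (E1cB) to give the E stilbene, whose geometry is erased in step 5; the aryl bromides are untouched by this catalyst.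

Step 4
Reactants: 7 4-(benzyloxy)benzaldehyde; 6 (E)-1-(benzyloxy)-3-{2-[2-(benzyloxy)-5-bromophenyl]ethenyl}-2,4-dibromo-5-methoxybenzene
Product: 9 (E)-1-(benzyloxy)-3-(2-{2-(benzyloxy)-5-[4-(benzyloxy)benzyl]phenyl}ethenyl)-2,4-bis[4-(benzyloxy)benzyl]-5-methoxybenzene, via 4-(benzyloxy)benzaldehyde hydrazone 8 (not isolated)
Conditions: 7 (4.5 equiv in all, three of them built into the product), N2H4·H2O (4.7 equiv), THF, rt, then 4 Å MS; then 6 (1.0 equiv), Ni(cod)2 (15 mol%), PMe3 (30 mol%), K3PO4 (4.5 equiv), THF/1,4-dioxane, 80 °C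
Reagents that add atoms: 4-(benzyloxy)benzaldehyde (two further equivalents), O=Cc1ccc(OCc2ccccc2)cc1.O=Cc1ccc(OCc2ccccc2)cc1
Why: Nickel-catalysed denitrogenative cross-coupling of an aldehyde hydrazone with aryl bromides, run three times on one substrate, so that three molecules of 7 (the reactant plus the two further equivalents) are built into each molecule of 6: each C–Br bond adds oxidatively to zerovalent nickel, the phosphate-generated hydrazonide of 8 forms the C–C bond at its former carbonyl carbon (which thus acts as a 4-(benzyloxy)benzyl anion), and base-induced loss of N2 leaves each ArCH2Ar link. Small PMe3 is chosen because both ring A bromides are flanked on two sides; the threefold coupling is the deliberate stretch of this known reaction type.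

Step 5
Reactants: 9 (E)-1-(benzyloxy)-3-(2-{2-(benzyloxy)-5-[4-(benzyloxy)benzyl]phenyl}ethenyl)-2,4-bis[4-(benzyloxy)benzyl]-5-methoxybenzene
Product: 10 2,4-bis(4-hydroxybenzyl)-3-{2-[2-hydroxy-5-(4-hydroxybenzyl)phenyl]ethyl}-5-methoxyphenol (target)
Conditions: H2 (3 bar), 10% Pd/C, THF/MeOH 1:1, rt
Reagents that add atoms: none
Why: Catalytic hydrogenation plus hydrogenolysis; the stilbene C=C is saturated and all five aryl benzyl ethers are cleaved, while the aryl methyl ether and the diarylmethane C–C bonds are inert, giving the achiral target.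

**Compound list**

1 | 3-hydroxy-5-methoxybenzaldehyde | COc1cc(O)cc(C=O)c1 | starting material
2 | 3-(benzyloxy)-5-methoxybenzaldehyde | COc1cc(OCc2ccccc2)cc(C=O)c1 | intermediate
3 | 3-(benzyloxy)-2,6-dibromo-5-methoxybenzaldehyde | COc1cc(OCc2ccccc2)c(Br)c(C=O)c1Br | intermediate
4 | 2-(benzyloxy)-5-bromobenzaldehyde | O=Cc1cc(Br)ccc1OCc1ccccc1 | starting material
5 | (E)-[2-(benzyloxy)-5-bromobenzylidene]hydrazine (hydrazone of 4) | N/N=C/c1cc(Br)ccc1OCc1ccccc1 | intermediate
6 | (E)-1-(benzyloxy)-3-{2-[2-(benzyloxy)-5-bromophenyl]ethenyl}-2,4-dibromo-5-methoxybenzene | COc1cc(OCc2ccccc2)c(Br)c(/C=C/c2cc(Br)ccc2OCc2ccccc2)c1Br | intermediate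
7 | 4-(benzyloxy)benzaldehyde | O=Cc1ccc(OCc2ccccc2)cc1 | starting material
8 | (E)-[4-(benzyloxy)benzylidene]hydrazine (hydrazone of 7) | N/N=C/c1ccc(OCc2ccccc2)cc1 | intermediate
9 | (E)-1-(benzyloxy)-3-(2-{2-(benzyloxy)-5-[4-(benzyloxy)benzyl]phenyl}ethenyl)-2,4-bis[4-(benzyloxy)benzyl]-5-methoxybenzene | COc1cc(OCc2ccccc2)c(Cc2ccc(OCc3ccccc3)cc2)c(/C=C/c2cc(Cc3ccc(OCc4ccccc4)cc3)ccc2OCc2ccccc2)c1Cc1ccc(OCc2ccccc2)cc1 | intermediate
10 | 2,4-bis(4-hydroxybenzyl)-3-{2-[2-hydroxy-5-(4-hydroxybenzyl)phenyl]ethyl}-5-methoxyphenol | COc1cc(O)c(Cc2ccc(O)cc2)c(CCc2cc(Cc3ccc(O)cc3)ccc2O)c1Cc1ccc(O)cc1 | target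

**Step count**

Total steps: 5. Longest linear sequence: 5 (1 → 2 → 3 → 6 → 9 → 10).

**Steps most likely to fail**

Step 4 is the most likely to fail. It asks for three couplings on one substrate, two of them at bromides flanked on both sides. N-arylation of 8, or plain Wolff–Kishner reduction of 8 to 4-(benzyloxy)toluene, can outrun C–C coupling. The fallback sets out from 6 and comes back at 9. The benzyl carbon is delivered as a preformed organozinc instead. Commercial 4-(benzyloxy)benzyl chloride (ClCc1ccc(OCc2ccccc2)cc1) is treated with Zn dust and LiCl in THF to give [4-(benzyloxy)benzyl]zinc chloride F1. Threefold Negishi coupling of F1 (4 equiv, three of them built in) with 6 under Pd(OAc)2/SPhos in THF at 60 °C then gives 9.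

Step 3 is the second risk. Aldehyde 3 is flanked by two bromines and hydrazone 5 carries an ortho benzyloxy group, so azine formation or arrest at the carbinol stage are the likely failures. The fallback sets out from 4 and comes back at 6. NaBH4 (MeOH, 0 °C) gives [2-(benzyloxy)-5-bromophenyl]methanol F2. PBr3 (CH2Cl2, 0 °C) gives 1-(benzyloxy)-4-bromo-2-(bromomethyl)benzene F3. Arbuzov reaction with P(OEt)3 (neat, 130 °C) gives diethyl {[2-(benzyloxy)-5-bromophenyl]methyl}phosphonate F4. Horner–Wadsworth–Emmons olefination of 3 with F4 (KOtBu, THF, 0 °C to rt) gives E-configured 6.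

Step 2 is the third risk. The formyl group and the first bromine deactivate the ring, so the second bromination may stall or, when forced, spill over to C4. The fallback sets out from 2 and comes back at 3. NaBH4 (MeOH, 0 °C) gives [3-(benzyloxy)-5-methoxyphenyl]methanol F5. Its carbonyl-free ring takes two bromines from NBS (2.05 equiv, MeCN, 0 °C) at the positions para to oxygen, giving [3-(benzyloxy)-2,6-dibromo-5-methoxyphenyl]methanol F6. MnO2 (CH2Cl2, rt) then returns aldehyde 3.

**Further compounds**

F1 | step 4 | [4-(benzyloxy)benzyl]zinc chloride | Cl[Zn]Cc1ccc(OCc2ccccc2)cc1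
F2 | step 3 | [2-(benzyloxy)-5-bromophenyl]methanol | OCc1cc(Br)ccc1OCc1ccccc1
F3 | step 3 | 1-(benzyloxy)-4-bromo-2-(bromomethyl)benzene | BrCc1cc(Br)ccc1OCc1ccccc1
F4 | step 3 | diethyl {[2-(benzyloxy)-5-bromophenyl]methyl}phosphonate | CCOP(=O)(Cc1cc(Br)ccc1OCc1ccccc1)OCC
F5 | step 2 | [3-(benzyloxy)-5-methoxyphenyl]methanol | COc1cc(OCc2ccccc2)cc(CO)c1
F6 | step 2 | [3-(benzyloxy)-2,6-dibromo-5-methoxyphenyl]methanol | COc1cc(OCc2ccccc2)c(Br)c(CO)c1Br
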